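The runs were computed on assumed constants.

A flask cannot put more than 100 percent of its charge into chains, so a straight-line rate carried over 4.0 min is not to be trusted. What can stay frozen is the fraction of the remaining free monomer that enters chains each minute.

| flask | free monomer | initiator | temperature | remark | time |
|---|---|---|---|---|---|
| gamma | 0.12 M | 0.46 mM | 98 °C | run made earlier |  |
| beta | 0.46 M | 0.46 mM | 125 °C | run made earlier |  |
| epsilon | 0.23 M | 0.23 mM | 98 °C | run made earlier |  |
| winter | 0.23 M | 0.46 mM |  | at 85 °C until 50 s, from then on at 135 °C | 4.0 min |
| autumn | 0.23 M | 0.46 mM | 110 °C |  | 4.0 min |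
| dawn | 0.23 M | 0.46 mM | 135 °C |  | 4.0 min |
| summer | 0.23 M | 0.46 mM | 85 °C |  | 4.0 min |

- gamma (time / min: monomer in chains / %): 0.417: 7.3; 0.833: 15.8; 1.50: 21.0; 2.50: 18.3; 5.00: 4.2
- beta (time / s: monomer in chains / %): 10.0: 16.7; 25.0: 17.7; 40.0: 11.6; 80.0: 1.2
- epsilon (time / min: monomer in chains / %): 0.417: 8.5; 0.833: 15.5; 1.50: 21.5; 2.50: 26.5; 5.00: 24.6

(each reading ± 1 percentage point)

- which flask leads in amount of monomer in chains, in percent of the free monomer charged ("all alike" within 1.5 percentage points) (winter / autumn / dawn / summer / all alike)
- how much monomer in chains is there at the end, in percent of the free monomer charged: winter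
- how much monomer in chains is there at the end, in percent of the free monomer charged: autumn
- how much monomer in chains is there at the end, in percent of the free monomer charged: dawn
- how much monomer in chains is there at the end, in percent of the free monomer charged: summer

Two of us argued over summer. One reads these curves as forming against losing, with heat favouring the loss, and beta, down to 1.2 % by 80.0 s, is the strong witness for that. I start from the filling and get a first figure for summer with loss set aside, as an admitted omission, for gamma at 98 °C falls from 18.3 % to 4.2 % between its last two readings.

Epsilon's first reading gives 0.204 min⁻¹, with the scatter of a reading. Gamma's first reading gives 0.175 min⁻¹, although gamma carries twice epsilon's c(initiator), with about half its c(free monomer). So I let the pace follow the product of c(initiator) and c(free monomer). The flasks' product is twice epsilon's, so I take 0.408 min⁻¹ for them at 98 °C. Beta's product is twice the flasks', so I halve its first reading and get 0.501 min⁻¹ for them at 125 °C, which is faster. With the logarithm of the pace on a straight line in temperature, summer at 85 °C gets 0.369 min⁻¹. This is my fill pace, the pseudo-first-order fraction of remaining free monomer entering chains per minute at the flasks' charge. Over 4.0 min it fills 77.2 %. That counts no loss, so I expect summer somewhat below it.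

The forecast, from the other side, says summer “forms more slowly and loses little” and gives 30 %, with autumn 3 %, dawn 0.2 %, winter 0.4 %, and summer leading.

The flasks give summer 50.5 %, leading, with autumn 0.0165 %, dawn 0 %, winter 0 %. The losing view keeps the hot region: from 110 °C upward, and in winter after its jump to 135 °C, its near-empty flasks stand.

    2 free monomer → homo dimer (k = 0.0390 M⁻¹ s⁻¹, Ea = 79.0 kJ mol⁻¹)
    free monomer + initiator → living end + monomer in chains (k = 1.10 M⁻¹ s⁻¹, Ea = 45.0 kJ mol⁻¹)
    free monomer + living end → monomer in chains + living end, rate k3*[living end]*[free monomer] (k = 65.0 M⁻¹ s⁻¹, Ea = 61.0 kJ mol⁻¹)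
    initiator ⇌ dormant form (K = 2.80, k = 0.0390 s⁻¹, Ea = 101 kJ mol⁻¹, ΔH = −37.0 kJ mol⁻¹)
    monomer in chains + living end → free monomer + living end, rate k5*[living end] as long as [monomer in chains] is above zero (k = 6.10 s⁻¹, Ea = 95.0 kJ mol⁻¹)
    (constants at 110 °C)

The largest single effect on the difference dawn minus summer is what temperature does to the turning of monomer in chains into free monomer: that difference is −50 percentage points as it stands and 9.9 points with this effect taken away. In summer, part of the gap below my figure is that same step. With that step taken away summer ends at 68.7 % instead of 50.5 %, against my no-loss 77.2 %. Carried down to the neighbour of summer at 60 °C, the pace becomes 0.305 min⁻¹ and fills 70.5 % without loss, and that neighbour ends lower, at 25.5 %.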